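all flasks: substrate 0.16 M
- amber: reagent 0.34 M; free catalyst 0.43 mM; temperature 80 °C; run made earlier
- teal: reagent 0.53 M; free catalyst 0.43 mM; temperature 98 °C; run made earlier
- red: reagent 0.24 M; free catalyst 0.65 mM; temperature 80 °C; run made earlier
- noon: reagent 0.240 M; free catalyst 0.43 mM; at 110 °C until 2.5 h, from then on at 85 °C; time 8.0 h
- spring: reagent 0.240 M; free catalyst 0.43 mM; temperature 110 °C; time 8.0 h
- dusk: reagent 0.240 M; free catalyst 0.43 mM; temperature 85 °C; time 8.0 h

| run | time / h | target / % | isomer of the product / % |
|---|---|---|---|
| amber | 2.00 | 1.7 | 0.4 |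
| amber | 3.00 | 2.4 | 0 |
| amber | 4.00 | 0.9 | 0 |
| amber | 8.00 | 8.8 | 0.7 |
| amber | 12.0 | 10.4 | 0 |
| amber | 20.0 | 15.0 | 0 |
| teal | 0.667 | 2.7 | 0 |
| teal | 2.00 | 9.5 | 0 |
| teal | 2.50 | 8.6 | 0.9 |
| teal | 5.00 | 18.4 | 0.4 |
| teal | 8.00 | 25.9 | 3.5 |
| teal | 10.0 | 34.6 | 4.8 |
| red | 2.00 | 1.9 | 0 |
| red | 3.00 | 3.5 | 0.2 |
| red | 6.00 | 6.9 | 1.4 |
| red | 12.0 | 12.3 | 1.3 |
| red | 20.0 | 23.1 | 0 |

(standard deviation of a reading: 1 percentage point)

- the flask that comes out highest in share of target in all that became target or isomer of the product, or "all alike" when all lie within 1.5 percentage points (noon / spring / dusk / all alike)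
- share of target in all that became target or isomer of the product, noon
- share of target in all that became target or isomer of the product, spring
- share of target in all that became target or isomer of the product, dusk

- what was read earlier has a scatter of 1 percentage point, one standard deviation

**First rung.** Time at temperature is what I watch here, so I order the earlier runs by time scale, fastest first. Teal shows 2.7 % of target at its first reading, 0.667 h, close to the pace of its later readings, so I see no start-up on this scale.

**Steady feed.** Teal reaches 34.6 % of target at 10.0 h. At that pace its substrate lasts 28.9 h, longer than the run. I therefore treat the feed of target as steady, which makes the mean age of the target t/2, with t the elapsed time.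

**Isomer clock.** Let target pass into isomer of the product with first-order constant k. For a steady feed, isomer over target is then the isomer number N = k·t/2, and the share of target is S = 1/(1 + N). The feed rate cancels. Teal's last reading gives k = 0.0277 /h at 98 °C, a clock of 36.1 h, the slowest rung, longer than the feed time. At 80 °C the red run shows 0 % of isomer beside 23.1 % of target at 20.0 h. Taking one standard deviation of isomer there as the isomer present gives k of about 0.00433 /h. That gives a rough activation energy, 112 kJ/mol, which I use as my value.

**My reckoning.** This gives k = 0.0869 /h at 110 °C and 0.00739 /h at 85 °C, far slower. For spring, N = 0.348, so S is 74.2 %. For dusk, N = 0.0296 and S is 97.1 %. For noon I count the hot leg, N = 0.109, and S is 90.2 %.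

**Forecast, flask.** The forecast names dusk and gives 85 % for noon, 58 % for spring and 98 % for dusk, on the ground that the late isomer “points to a secondary change of the target”. The flasks give 90.8 % for noon, 73.1 % for spring and 98.2 % for dusk, so dusk stands highest.

    reagent + free catalyst → catalyst intermediate A (k = 590 /M/h, Ea = 81.0 kJ/mol)
    substrate + catalyst intermediate A → catalyst intermediate B (k = 1200 /M/h, Ea = 49.0 kJ/mol)
    catalyst intermediate B ⇌ catalyst intermediate C (K = 32.0, k = 93.0 /h, Ea = 100 kJ/mol, ΔH = −35.0 kJ/mol)
    catalyst intermediate C → free catalyst + target (k = 120 /h, Ea = 98.0 kJ/mol)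
    target ⇌ isomer of the product (K = 23.0, k = 0.0790 /h, Ea = 129 kJ/mol, ΔH = −8.00 kJ/mol)
    (constants at 110 °C)

**One reason.** Between spring and dusk the share differs by 25 percentage points, and the largest single effect is what temperature does to the passing of target into isomer of the product. With that effect taken away, the difference is 0.11 points. Spring stands at N = 0.367 at 8.00 h. A neighbour of spring charged with 0.040 M of substrate has 5.5 % of it left, so its feed is not steady. Its N is 0.481, which with my k means a mean target age of 5.54 h, older than t/2, and a share of 67.5 %.

Readings and results are simulated for substances that don't exist; noise was put on by code.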